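## Structural features

Betaethrin E is a diaryl ether of two tetrasubstituted benzene rings that carries a C16 acyl chain. Ring A is a benzyl alcohol ring esterified with palmitic acid at its CH2O group. Going round ring A from the CH2O-bearing carbon, it has CH, C–OMe, CH, C–OH and the ether carbon, so the ether oxygen lies between the hydroxyl and the CH2O substituent. Ring B is a methyl salicylate: the ester carbon is flanked by the ether carbon and a chelated C–OH, and a methyl group stands para to the ester. There is no stereocentre and no stereogenic double bond, so no stereochemical relationship has to be set. The fragile groups are the primary benzylic palmitate (transesterification, acyl transfer to the phenols), the two free phenols and the salicylate ester. The real difficulty is the ether, whose two carbons each carry two ortho substituents, together with the need for three different oxygen substituents (OH, OMe, OAr) on defined ring A carbons. The key step uses the fact that the ring A atoms C(OH)–CH–C(OMe)–CH are a masked 3-methoxycyclobutenone (carbonyl carbon becomes C–OH), while the CH2O-bearing carbon and the ether carbon are a 2-aryloxyvinyl unit whose oxygen already carries ring B.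

## Logic of the disconnections

19 to 17 and 18. The acyl C–O bond of the benzylic ester is cut. The most labile function is thus made last and the long chain stays out of all earlier chemistry. The forward step must acylate one primary alcohol beside two phenols, which calls for an enzyme.

17 to 16. Two O–Si bonds are cut, one on the benzylic oxygen and one on the ring B phenol. One deprotection then serves both positions. The forward step must not ionise the benzylic alcohol or touch the methyl ester.

16 to 7 and 12 (through 15, 14 and 13). Two C–C bonds of ring A are cut: the bond between the C–OH carbon and the ether carbon, and the bond between the CH next to the CH2O-bearing carbon and that carbon. Ring A falls apart into a four-carbon and a two-carbon piece. The hindered ether is then an enol ether, and OH, OMe and OAr are differentiated from the outset. The forward step needs a coupling at the chlorinated carbon and a ring opening and ring closure that outrun capture of the ketene.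

7 to 6. The C–Sn bond is cut, because an alkenyl bromide is the stable carrier of that position. The forward step must keep the alkene geometry and tolerate an enol ether and two silyl ethers.

6 to 5. Two O–Si bonds are cut. One silylation protects the primary alcohol and removes the acidic phenol before tin and ketene chemistry.

5 to 4. A C–H bond at the carbinol carbon is cut (aldehyde oxidation level). The enal is what addition–elimination delivers. The forward reduction must be 1,2 and must not expel the aryloxy group.

4 to 2 and 3. The vinyl C–O bond is cut. The ether oxygen is attached to an sp2 carbon by addition–elimination and not by a hindered aryl coupling. The forward step must stop at mono-vinylation of the symmetric diphenol.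

2 to 1. The O–S bond is cut. The enol of a malonaldehyde becomes a leaving group in one step.

12 to 11. The C–Cl bond is cut. The alcohol is the storable precursor of a reactive chloride. The forward step must substitute without ionising the ring.

11 to 10. A C–H bond is cut (ketone to carbinol). Hydride must choose the carbonyl next to the methoxy-bearing carbon, so that the methoxy enone stays intact.

10 to 8 (through 9). A C–H bond and the carbonyl transposition are undone. The symmetric diester makes the first hydride addition unambiguous, and acid then removes one methoxy group.

## Other disconnections considered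

Alternative 1: The cut falls on ring B, at the ether C–O bond and at the bond from the ring to the carboxyl carbon. This leaves an aryne, a phenoxide and a one-carbon electrophile.
- **Forward step:** Fluoride would release the aryne from silyl triflate A1 beside the caesium phenoxide of A2 under carbon dioxide A3. The phenoxide oxygen should attack the aryne carbon remote from the OMOM group, because the charge then develops between two oxygen substituents. That aryl anion should be carboxylated by A3 to give acid A4.
- **In favour:** Three components are joined in one operation. The ether is formed by an aryne capture that should tolerate the two ortho substituents of A2. No tin and no strained ketone are needed. On these points it is the equal or the better of the chosen plan.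
- **Against:** A2 must be made with its three oxygen functions already differentiated, which the chosen plan avoids. A1 needs several steps of its own. Protonation of the aryl anion may compete with capture of A3. A4 still needs esterification and removal of two MOM groups before the two closing steps.
- **Comparison:** It is more convergent in structure. Its mechanism is polar and rests on inductive regiocontrol, where the chosen plan has constitutional control from a pericyclic cascade. By a rough count it needs about two more operations.

Alternative 2: Ring A is again built from non-aromatic pieces, on a benzofuranone that already holds ring B and the ether oxygen. The bonds cut are the one from the ether carbon to the CH2O-bearing carbon and the one from the neighbouring C–OH carbon to its CH.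
- **Forward step:** An alkoxide base would give the C2 enolate of keto ester A5. This adds to the silyloxymethyl-bearing alkyne carbon of ynone A6 (Michael addition). The methyl ketone enolate then attacks the ester (Claisen condensation) to close spiro dienone A7. Methanolysis of A7 would cleave the bond between the benzofuranone carbonyl and the spiro carbon and give triphenol A8, with the methyl ester formed in the same event.
- **In favour:** The chemistry is polar and tin-free and uses cheap components. The ester and the ether are unveiled together. By a rough count the step total is equal to or slightly below that of the chosen plan, so on step economy it is the equal or the better.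
- **Against:** Both C–C bond formations are reversible. The free hydroxyl of A5 consumes base. O- and C-alkylation compete. The OMe of ring A must be installed late, by a selective methylation of one of three phenols in A8 or of the enol in A7.
- **Comparison:** Both plans avoid an aryl–oxygen coupling. The chosen plan fixes OH and OMe by construction and ends in an irreversible aromatisation, while this one is shorter but carries a regiochemical risk at the methylation.

Alternative 3: The cut is in ring B, at the bond between the ester-bearing carbon and the C–OH carbon and at the bond between the methyl-bearing carbon and the adjacent CH.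
- **Forward step:** Pyrone A9 and ketene acetal A10 would undergo a Diels–Alder reaction on heating. The CH2 carbon of A10 bonds to pyrone C6 and the acetal carbon to C3. Loss of carbon dioxide and silanol should give salicylate A11.
- **In favour:** Ring B arrives with its hydroxyl and ester already differentiated, so no mono-functionalisation of a symmetric diphenol such as 3 is needed. This is a point on which it is better than the chosen plan. The regiochemistry of the cycloaddition follows the polarisation of both partners.
- **Against:** A9 must be made by addition–elimination of the doubly ortho-substituted phenol A2 on an activated pyrone. A2 again requires a differentiated ring A, and a MOM group must be removed at the end.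
- **Comparison:** The two plans are mirror images in structure (arene B or arene A made last). Both are pericyclic and end in aromatisation. The step count should be similar, but the oxygen pattern of ring A is easier to set in the chosen plan.

Key step: step 9

Remarks on the chemistry, each in one line:
- The ring B phenol is carried through the key step as its TBS ether (7 and 16), which leaves the skeletons and the bonds formed unchanged, keeps an acidic OH away from the stannane and the ketene, and costs no step because both silyl ethers fall in step 10.
- The stannane 7 is the Z isomer (tin cis to aryloxy); the same geometry is called E in 13 because CH2OSi outranks the ring carbon, and either geometry would end in 16 since the alkene becomes part of the arene.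
- In 12 the chlorinated carbon and the vinylic CH are both bonded to the carbonyl carbon and to the methoxy carbon, so substitution with or without allylic shift gives one constitution.
- Assumption: 2 is drawn as the Z isomer; its geometry is lost in the addition–elimination, so a mixture would serve.

## Route

Step 1
Reactants: 1 bromomalonaldehyde (2-bromopropanedial)
Product: 2 (Z)-2-bromo-3-oxoprop-1-en-1-yl 4-methylbenzenesulfonate
Conditions: TsCl, Et3N, CH2Cl2, 0 °C
Reagents that add atoms: p-toluenesulfonyl chloride, Cc1ccc(cc1)S(Cl)(=O)=O
Why: O-sulfonylation of the acidic enol should give a vinylogous mixed anhydride, an enal activated for addition–elimination at its β-carbon (enol tosylate formation).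

Step 2
Reactants: 2 (Z)-2-bromo-3-oxoprop-1-en-1-yl 4-methylbenzenesulfonate; 3 methyl 2,6-dihydroxy-4-methylbenzoate
Product: 4 methyl 2-{[(Z)-2-bromo-3-oxoprop-1-en-1-yl]oxy}-6-hydroxy-4-methylbenzoate
Conditions: 3 (1.5 equiv.), K2CO3, MeCN, 0 °C to rt
Reagents that add atoms: none
Why: The phenoxide should add to the β-carbon and expel tosylate (vinylic nucleophilic substitution by addition–elimination), and the product should settle with the aryloxy group trans to the formyl group. The second hydroxyl stays chelated to the ester, and the excess of 3 should hold back double vinylation.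

Step 3
Reactants: 4 methyl 2-{[(Z)-2-bromo-3-oxoprop-1-en-1-yl]oxy}-6-hydroxy-4-methylbenzoate
Product: 5 methyl 2-{[(Z)-2-bromo-3-hydroxyprop-1-en-1-yl]oxy}-6-hydroxy-4-methylbenzoate
Conditions: NaBH4, CeCl3·7H2O, THF–MeOH, −40 °C
Reagents that add atoms: none
Why: Luche reduction should deliver hydride to the cerium-activated aldehyde faster than conjugate addition can expel the aryloxy group, and the hindered, chelated aryl ester should not react at this temperature.

Step 4
Reactants: 5 methyl 2-{[(Z)-2-bromo-3-hydroxyprop-1-en-1-yl]oxy}-6-hydroxy-4-methylbenzoate
Product: 6 methyl 2-{[(Z)-2-bromo-3-(tert-butyldimethylsilyloxy)prop-1-en-1-yl]oxy}-6-(tert-butyldimethylsilyloxy)-4-methylbenzoate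
Conditions: TBSCl (2.5 equiv.), imidazole, DMF, rt to 40 °C
Reagents that add atoms: tert-butyldimethylsilyl chloride, CC(C)(C)[Si](C)(C)Cl
Why: Silylation of both hydroxyls (primary first, chelated phenol with the excess) avoids any need for chemoselectivity and gives a neutral substrate for the tin and ketene steps.

Step 5
Reactants: 6 methyl 2-{[(Z)-2-bromo-3-(tert-butyldimethylsilyloxy)prop-1-en-1-yl]oxy}-6-(tert-butyldimethylsilyloxy)-4-methylbenzoate
Product: 7 methyl 2-(tert-butyldimethylsilyloxy)-4-methyl-6-{[(Z)-3-(tert-butyldimethylsilyloxy)-2-(tributylstannyl)prop-1-en-1-yl]oxy}benzoate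
Conditions: (Bu3Sn)2, Pd(PPh3)4 (5 mol %), toluene, 100 °C
Reagents that add atoms: hexabutylditin, CCCC[Sn](CCCC)(CCCC)[Sn](CCCC)(CCCC)CCCC
Why: Zerovalent palladium should insert into the alkenyl C–Br bond, the ditin transfers a stannyl group and reductive elimination forms the C–Sn bond with retention of geometry (palladium-catalysed stannylation of an alkenyl halide). Purification on base-washed silica should prevent protodestannylation.

Step 6
Reactants: 8 dimethyl squarate (3,4-dimethoxycyclobut-3-ene-1,2-dione)
Product: 10 3-methoxycyclobut-3-ene-1,2-dione (methyl semisquarate), via 4-hydroxy-2,3-dimethoxycyclobut-2-en-1-one 9 (not isolated)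
Conditions: LiAlH(OtBu)3, THF, −78 to −20 °C; then conc. HCl (cat.), CH2Cl2, rt
Reagents that add atoms: water, O
Why: The bulky hydride should add once to one of the two equivalent carbonyls. Acid then ionises the hydroxyl of 9 to a methoxy-stabilised cyclobutenyl cation, water adds at the methoxy-bearing terminus and methanol is lost (reduction followed by 1,3-carbonyl transposition).

Step 7
Reactants: 10 3-methoxycyclobut-3-ene-1,2-dione
Product: 11 4-hydroxy-3-methoxycyclobut-2-en-1-one (racemic)
Conditions: LiAlH(OtBu)3 (1.0 equiv.), THF, −78 °C
Reagents that add atoms: none
Why: 1,2-Reduction should occur at the carbonyl next to the methoxy-bearing carbon, because the other carbonyl is deactivated as a vinylogous ester. This is the site at which carbon nucleophiles add to 3-alkoxycyclobutenediones, and the product keeps the β-methoxy enone.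

Step 8
Reactants: 11 4-hydroxy-3-methoxycyclobut-2-en-1-one
Product: 12 4-chloro-3-methoxycyclobut-2-en-1-one (racemic)
Conditions: SOCl2, 2,6-lutidine, CH2Cl2, −20 to 0 °C; used at once as a solution
Reagents that add atoms: thionyl chloride, ClS(Cl)=O
Why: The chlorosulfite of the activated α-ketol should be displaced by chloride (deoxychlorination). Direct and allylically shifted substitution give the same constitution, and the hindered base removes HCl without attacking the product.

Step 9
Reactants: 12 4-chloro-3-methoxycyclobut-2-en-1-one; 7 methyl 2-(tert-butyldimethylsilyloxy)-4-methyl-6-{[(Z)-3-(tert-butyldimethylsilyloxy)-2-(tributylstannyl)prop-1-en-1-yl]oxy}benzoate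
Product: 16 methyl 2-(tert-butyldimethylsilyloxy)-6-[2-(tert-butyldimethylsilyloxymethyl)-6-hydroxy-4-methoxyphenoxy]-4-methylbenzoate, via alkenylcyclobutenone 13 (not isolated), via dienylketene 14 (not isolated), via cyclohexa-2,4-dienone 15 (not isolated)
Conditions: 12 (1.3 equiv.), Pd2(dba)3 (2.5 mol %), tri(2-furyl)phosphine (10 mol %), dioxane, 50 °C; then 100 °C, 0.02 M
Reagents that add atoms: none
Why: Zerovalent palladium should insert into the C–Cl bond of 12, the alkenyl group of 7 is transferred from tin with retention, and reductive elimination forms the first C–C bond, to the CH2O-bearing carbon, in 13 (Stille coupling). Because both carbons next to the chlorinated position are bonded to the carbonyl and to the methoxy carbon alike, coupling with or without allylic shift gives the same 13, so no site selectivity is needed. At 100 °C 13 should undergo reversible conrotatory 4π opening to 14, and only the isomer with the alkenyl group turned inward can react further. Disrotatory 6π electrocyclisation then joins the ketene carbon to the aryloxy-bearing carbon, which closes the six-membered ring A as dienone 15 by the only ring closure the connectivity allows. Enolisation of 15 gives phenol 16 irreversibly, with the ketene oxygen as the OH next to the ether carbon and the cyclobutenone methoxy as the OMe. The closest known reaction type is the palladium-catalysed coupling of 4-chlorocyclobutenones with alkenylstannanes followed by thermal benzannulation of the 4-alkenylcyclobutenones. No stereocentre is created, and the stereocentres of 12, 13 and 15 and the alkene geometry are erased on aromatisation. The step needs oxidative addition at C–Cl only and a ring closure faster than capture of the ketene; the weak phosphine ligand, the silylated ring B phenol and the dilution are meant to secure this.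

Step 10
Reactants: 16 methyl 2-(tert-butyldimethylsilyloxy)-6-[2-(tert-butyldimethylsilyloxymethyl)-6-hydroxy-4-methoxyphenoxy]-4-methylbenzoate
Product: 17 methyl 2-hydroxy-6-[2-hydroxy-6-(hydroxymethyl)-4-methoxyphenoxy]-4-methylbenzoate
Conditions: HF·pyridine, pyridine, THF, 0 °C to rt
Reagents that add atoms: none
Why: Fluoride should cleave the aryl and the primary alkyl silyl ether in one operation. The buffered medium should promote neither ionisation of the benzylic alcohol nor its lactonisation onto the ring B ester.

Step 11
Reactants: 17 methyl 2-hydroxy-6-[2-hydroxy-6-(hydroxymethyl)-4-methoxyphenoxy]-4-methylbenzoate; 18 vinyl palmitate (ethenyl hexadecanoate)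
Product: 19 betaethrin E, [3-hydroxy-2-(3-hydroxy-2-methoxycarbonyl-5-methylphenoxy)-5-methoxyphenyl]methyl hexadecanoate
Conditions: 18 (3 equiv.), immobilised Candida antarctica lipase B (Novozym 435), 2-MeTHF, 40 °C
Reagents that add atoms: none
Why: Lipase-catalysed transesterification should acylate the primary alcohol only, since the enzyme does not accept the hindered phenols. The reaction is irreversible because the vinyl alcohol released tautomerises to acetaldehyde.

## Compound list

1 | bromomalonaldehyde (2-bromopropanedial) | O=CC(Br)C=O | starting material
2 | (Z)-2-bromo-3-oxoprop-1-en-1-yl 4-methylbenzenesulfonate | Cc1ccc(cc1)S(=O)(=O)O/C=C(\Br)C=O | intermediate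
3 | methyl 2,6-dihydroxy-4-methylbenzoate | COC(=O)c1c(O)cc(C)cc1O | starting material
4 | methyl 2-{[(Z)-2-bromo-3-oxoprop-1-en-1-yl]oxy}-6-hydroxy-4-methylbenzoate | COC(=O)c1c(O)cc(C)cc1O/C=C(\Br)C=O | intermediate
5 | methyl 2-{[(Z)-2-bromo-3-hydroxyprop-1-en-1-yl]oxy}-6-hydroxy-4-methylbenzoate | COC(=O)c1c(O)cc(C)cc1O/C=C(\Br)CO | intermediate
6 | methyl 2-{[(Z)-2-bromo-3-(tert-butyldimethylsilyloxy)prop-1-en-1-yl]oxy}-6-(tert-butyldimethylsilyloxy)-4-methylbenzoate | COC(=O)c1c(O[Si](C)(C)C(C)(C)C)cc(C)cc1O/C=C(\Br)CO[Si](C)(C)C(C)(C)C | intermediate
7 | methyl 2-(tert-butyldimethylsilyloxy)-4-methyl-6-{[(Z)-3-(tert-butyldimethylsilyloxy)-2-(tributylstannyl)prop-1-en-1-yl]oxy}benzoate | COC(=O)c1c(O[Si](C)(C)C(C)(C)C)cc(C)cc1O/C=C(\[Sn](CCCC)(CCCC)CCCC)CO[Si](C)(C)C(C)(C)C | intermediate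
8 | dimethyl squarate (3,4-dimethoxycyclobut-3-ene-1,2-dione) | COC1=C(OC)C(=O)C1=O | starting material
9 | 4-hydroxy-2,3-dimethoxycyclobut-2-en-1-one (racemic) | COC1=C(OC)C(O)C1=O | intermediate (not isolated)
10 | 3-methoxycyclobut-3-ene-1,2-dione (methyl semisquarate) | COC1=CC(=O)C1=O | intermediate
11 | 4-hydroxy-3-methoxycyclobut-2-en-1-one (racemic) | COC1=CC(=O)C1O | intermediate
12 | 4-chloro-3-methoxycyclobut-2-en-1-one (racemic) | COC1=CC(=O)C1Cl | intermediate
13 | methyl 2-(tert-butyldimethylsilyloxy)-6-{[(1E)-3-(tert-butyldimethylsilyloxy)-2-(2-methoxy-4-oxocyclobut-2-en-1-yl)prop-1-en-1-yl]oxy}-4-methylbenzoate (racemic; ring cis to aryloxy) | COC(=O)c1c(O[Si](C)(C)C(C)(C)C)cc(C)cc1O/C=C(\C1C(OC)=CC1=O)CO[Si](C)(C)C(C)(C)C | intermediate (not isolated)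
14 | methyl 2-(tert-butyldimethylsilyloxy)-6-{[(1E,3E)-2-(tert-butyldimethylsilyloxymethyl)-4-methoxy-6-oxohexa-1,3,5-trien-1-yl]oxy}-4-methylbenzoate (dienylketene, chain ends cis about the central double bond) | COC(=O)c1c(O[Si](C)(C)C(C)(C)C)cc(C)cc1O/C=C(CO[Si](C)(C)C(C)(C)C)\C=C(OC)/C=C=O | intermediate (not isolated)
15 | methyl 2-(tert-butyldimethylsilyloxy)-6-{[2-(tert-butyldimethylsilyloxymethyl)-4-methoxy-6-oxocyclohexa-2,4-dien-1-yl]oxy}-4-methylbenzoate (racemic) | COC(=O)c1c(O[Si](C)(C)C(C)(C)C)cc(C)cc1OC1C(=O)C=C(OC)C=C1CO[Si](C)(C)C(C)(C)C | intermediate (not isolated)
16 | methyl 2-(tert-butyldimethylsilyloxy)-6-[2-(tert-butyldimethylsilyloxymethyl)-6-hydroxy-4-methoxyphenoxy]-4-methylbenzoate | COC(=O)c1c(O[Si](C)(C)C(C)(C)C)cc(C)cc1Oc1c(O)cc(OC)cc1CO[Si](C)(C)C(C)(C)C | intermediate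
17 | methyl 2-hydroxy-6-[2-hydroxy-6-(hydroxymethyl)-4-methoxyphenoxy]-4-methylbenzoate | COC(=O)c1c(O)cc(C)cc1Oc1c(O)cc(OC)cc1CO | intermediate
18 | vinyl palmitate (ethenyl hexadecanoate) | CCCCCCCCCCCCCCCC(=O)OC=C | starting material
19 | betaethrin E, [3-hydroxy-2-(3-hydroxy-2-methoxycarbonyl-5-methylphenoxy)-5-methoxyphenyl]methyl hexadecanoate | CCCCCCCCCCCCCCCC(=O)OCc1cc(OC)cc(O)c1Oc1cc(C)cc(O)c1C(=O)OC | target

## Step count and least certain steps

Total step count: 11. Longest linear sequence: 8 steps (steps 1 to 5, 9, 10 and 11, from 1). The cyclobutenone branch (steps 6 to 8) joins at step 9.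

**Step 9 (key step).** The most likely failure is slow transfer of the α-branched, β-oxygenated alkenyl group from tin to palladium. During that time 12, which itself ring-opens on heating, would decompose and 7 would suffer protodestannylation. A second risk is capture of ketene 14 by nucleophiles if the inward aryloxy group slows the 6π closure. The fallback sets out from 7 (with 12) and comes back at 16. Iododestannylation (I2, CH2Cl2, 0 °C) would give methyl 2-(tert-butyldimethylsilyloxy)-6-{[(Z)-3-(tert-butyldimethylsilyloxy)-2-iodoprop-1-en-1-yl]oxy}-4-methylbenzoate F1. Iodine–magnesium exchange (i-PrMgCl·LiCl, THF, −40 °C) would give the alkenylmagnesium chloride F2, and ZnCl2 the alkenylzinc chloride F3. F3 would be coupled with 12 at room temperature (Pd2(dba)3, tri(2-furyl)phosphine; Negishi coupling), and the resulting 13 would be heated in dioxane to 16.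

**Step 2.** The phenoxide may attack sulfur (sulfonyl transfer) in place of the β-carbon, and a second vinylation of the product may compete. The fallback sets out from 1 and comes back at 4. Oxalyl chloride with catalytic DMF in CH2Cl2 would convert the enol into the vinylogous acid chloride (Z)-2-bromo-3-chloroprop-2-enal F4, which has no sulfur electrophile. F4 would be treated with an excess of 3 and K2CO3 in MeCN to give 4 by the same addition–elimination.

**Step 5.** Oxidative addition to the electron-rich, branched alkenyl bromide may be sluggish, so that reductive debromination and homocoupling take over. The fallback sets out from 6 and comes back at 7. Bromine–lithium exchange (t-BuLi, 2 equiv., THF–Et2O, −100 °C), which should outrun attack on the doubly ortho-flanked ester, would give the alkenyllithium F5, which is stabilised by the cis aryloxy group. Quenching with Bu3SnCl would give 7.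

**Step 7.** Hydride may be delivered in part to the vinylogous ester carbonyl or may displace methoxide by conjugate addition, and the small α-ketol may not survive work-up. The fallback fixes the oxygen pattern by cycloaddition. It sets out from no numbered compound, since it replaces 8, 10 and 11, and comes back at 12. Commercial 2-chloro-1,1-dimethoxyethane F6 would be converted with NaNH2 in liquid ammonia into methoxyacetylene F7. [2+2] Cycloaddition of F7 with dichloroketene (trichloroacetyl chloride, zinc–copper couple, Et2O) would give 4,4-dichloro-3-methoxycyclobut-2-en-1-one F8. The ketene carbonyl carbon bonds to the unsubstituted alkyne carbon, so the 1,3-relationship of carbonyl and methoxy is fixed. Removal of one chlorine with zinc dust (1 equiv.) in acetic acid at low temperature would give 12.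

**Step 8.** Acid-promoted ionisation of the chlorosulfite, with loss of methanol, ring opening or oligomerisation, may occur during chlorination or on concentration. The fallback sets out from 11 and comes back at 16. Neutral Appel bromination (CBr4, PPh3, CH2Cl2, −20 °C) would give 4-bromo-3-methoxycyclobut-2-en-1-one F9. Its filtered solution would be used in place of 12 under the conditions of step 9, and the more reactive C–Br bond should also allow a lower coupling temperature.

## Further compounds

F1 | step 9 | methyl 2-(tert-butyldimethylsilyloxy)-6-{[(Z)-3-(tert-butyldimethylsilyloxy)-2-iodoprop-1-en-1-yl]oxy}-4-methylbenzoate | COC(=O)c1c(O[Si](C)(C)C(C)(C)C)cc(C)cc1O/C=C(\I)CO[Si](C)(C)C(C)(C)C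
F2 | step 9 | chloro{(Z)-3-(tert-butyldimethylsilyloxy)-1-[3-(tert-butyldimethylsilyloxy)-2-(methoxycarbonyl)-5-methylphenoxy]prop-1-en-2-yl}magnesium | COC(=O)c1c(O[Si](C)(C)C(C)(C)C)cc(C)cc1O/C=C(\[Mg]Cl)CO[Si](C)(C)C(C)(C)C
F3 | step 9 | chloro{(Z)-3-(tert-butyldimethylsilyloxy)-1-[3-(tert-butyldimethylsilyloxy)-2-(methoxycarbonyl)-5-methylphenoxy]prop-1-en-2-yl}zinc | COC(=O)c1c(O[Si](C)(C)C(C)(C)C)cc(C)cc1O/C=C(\[Zn]Cl)CO[Si](C)(C)C(C)(C)C
F4 | step 2 | (Z)-2-bromo-3-chloroprop-2-enal | Cl/C=C(\Br)C=O
F5 | step 5 | {(E)-3-(tert-butyldimethylsilyloxy)-1-[3-(tert-butyldimethylsilyloxy)-2-(methoxycarbonyl)-5-methylphenoxy]prop-1-en-2-yl}lithium (lithium cis to aryloxy) | COC(=O)c1c(O[Si](C)(C)C(C)(C)C)cc(C)cc1O/C=C(\[Li])CO[Si](C)(C)C(C)(C)C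
F6 | step 7 | 2-chloro-1,1-dimethoxyethane | COC(CCl)OC
F7 | step 7 | methoxyacetylene (methoxyethyne) | COC#C
F8 | step 7 | 4,4-dichloro-3-methoxycyclobut-2-en-1-one | COC1=CC(=O)C1(Cl)Cl
F9 | step 8 | 4-bromo-3-methoxycyclobut-2-en-1-one (racemic) | COC1=CC(=O)C1Br
A1 | alternative 1 | 3-(methoxymethoxy)-5-methyl-2-(trimethylsilyl)phenyl trifluoromethanesulfonate | COCOc1cc(C)cc(OS(=O)(=O)C(F)(F)F)c1[Si](C)(C)C
A2 | alternative 1 | 2-(tert-butyldimethylsilyloxymethyl)-4-methoxy-6-(methoxymethoxy)phenol | Oc1c(CO[Si](C)(C)C(C)(C)C)cc(OC)cc1OCOC
A3 | alternative 1 | carbon dioxide | O=C=O
A4 | alternative 1 | 2-[2-(tert-butyldimethylsilyloxymethyl)-4-methoxy-6-(methoxymethoxy)phenoxy]-6-(methoxymethoxy)-4-methylbenzoic acid | OC(=O)c1c(OCOC)cc(C)cc1Oc1c(CO[Si](C)(C)C(C)(C)C)cc(OC)cc1OCOC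
A5 | alternative 2 | methyl 4-hydroxy-6-methyl-3-oxo-2,3-dihydro-1-benzofuran-2-carboxylate (racemic) | COC(=O)C1Oc2cc(C)cc(O)c2C1=O
A6 | alternative 2 | 5-(tert-butyldimethylsilyloxy)pent-3-yn-2-one | CC(=O)C#CCO[Si](C)(C)C(C)(C)C
A7 | alternative 2 | 6'-(tert-butyldimethylsilyloxymethyl)-4,4'-dihydroxy-6-methyl-3H-spiro[1-benzofuran-2,1'-cyclohexa-3',5'-diene]-2',3-dione (racemic) | Cc1cc(O)c2C(=O)C3(Oc2c1)C(=O)C=C(O)C=C3CO[Si](C)(C)C(C)(C)C
A8 | alternative 2 | methyl 2-[2-(tert-butyldimethylsilyloxymethyl)-4,6-dihydroxyphenoxy]-6-hydroxy-4-methylbenzoate | COC(=O)c1c(O)cc(C)cc1Oc1c(O)cc(O)cc1CO[Si](C)(C)C(C)(C)C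
A9 | alternative 3 | methyl 4-[2-(tert-butyldimethylsilyloxymethyl)-4-methoxy-6-(methoxymethoxy)phenoxy]-6-methyl-2-oxo-2H-pyran-3-carboxylate | COC(=O)C1=C(Oc2c(CO[Si](C)(C)C(C)(C)C)cc(OC)cc2OCOC)C=C(C)OC1=O
A10 | alternative 3 | 1,1-bis(trimethylsilyloxy)ethene | C=C(O[Si](C)(C)C)O[Si](C)(C)C
A11 | alternative 3 | methyl 2-[2-(tert-butyldimethylsilyloxymethyl)-4-methoxy-6-(methoxymethoxy)phenoxy]-6-hydroxy-4-methylbenzoate | COC(=O)c1c(O)cc(C)cc1Oc1c(CO[Si](C)(C)C(C)(C)C)cc(OC)cc1OCOC
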